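The data stem from a simulated flask with constants of no real substance, noise included.

- No rate constant is given here, so the charges and readings must stand in for constants. Ochre is the flask asked about, followed so far, and violet is the same recipe with more free base.

| setting | ochre | violet | flask |
|---|---|---|---|
| electrophile | 0.13 M | 0.13 M | 0.13 M |
| nucleophile | 0.90 equiv | 0.90 equiv | 0.900 equiv |
| free base | 3 equiv | 6 equiv | 3.00 equiv |
| protic impurity | 0.039 M | 0.039 M | 0.0390 M |
| remark | the very flask that is asked about, followed so far | run made earlier |  |
| time |  |  | 12 min |

| run | time / min | product / % | electrophile / % |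
|---|---|---|---|
| ochre | 0.500 | 30.6 | 63.8 |
| ochre | 1.33 | 41.3 | 48.5 |
| ochre | 2.50 | 44.5 | 39.9 |
| ochre | 4.00 | 45.3 | 35.3 |
| ochre | 6.00 | 46.3 | 31.9 |
| ochre | 8.00 | 46.9 | 29.8 |
| ochre | 10.0 | 46.9 | 27.8 |
| violet | 0.167 | 16.3 | 80.8 |
| violet | 0.333 | 25.6 | 70.0 |
| violet | 0.667 | 34.8 | 59.0 |
| violet | 1.00 | 39.0 | 51.7 |
| violet | 1.33 | 40.5 | 48.7 |
| violet | 2.00 | 43.8 | 43.8 |
| violet | 2.50 | 44.4 | 42.0 |

(scatter of a reading: 0.5 percentage points)

- Wednesday's: at 12 min take out 90 % of the acid set free then present, then wait 12 min
- Monday's: at 12 min add electrophile, 50.0 % of the amount charged, then wait 12 min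
- Friday's: at 12 min add nucleophile, 50.0 % of the amount charged, then wait 12 min
- Sunday's: at 12 min add free base, 100 % of the amount charged, then wait 12 min
- Tuesday's: change nothing and wait 12 min more

- product, in percent of the electrophile first charged, at 12 min
- the option that brings most further product ("none" if no option brings more than 2 percentage points) (Wednesday's / Monday's / Friday's / Sunday's / Tuesday's / none)
- product present, in percent of the electrophile first charged, after Wednesday's
- product present, in percent of the electrophile first charged, after Tuesday's

- Free base hardly needs to be known well: going from 3 equiv to 6 equiv gave 44.5 % against 44.4 % of product at 2.50 min, with a scatter of 0.5 percentage points.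
- Time matters little: from 6.00 min to 10.0 min, ochre's product crept from 46.3 % to 46.9 %. Extended, that gives 47.2 % now and a further 1.8 points over the wait, a rough figure given the scatter.
- Protic impurity moves electrophile rather than the stall: its charge equals 30.0 % of the electrophile, and ochre's balance was short by 25 points at 10.0 min.
- Nucleophile must be known well. Ochre stalls with 27.8 % of electrophile unused, which fits each product costing two nucleophile, one reacting and one holding the acid. Nucleophile is the limiting reagent, and the stall level C, the nucleophile equivalents divided by two, is 45.0 %. C is an estimate of where product slows, not a limit on it: ochre already read 46.9 % at 10.0 min.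
- Friday's raises C by 22 points. Ochre's electrophile, less what the impurity can still take, is 23 points, more than that rise, so I pick Friday's.
- The acid appears to sit on nucleophile, given the base result, so I expect Wednesday's to bring about what waiting brings, near 49.0 %.
- The forecast gave 47.4 % now, Friday's as best, 67 % after Wednesday's, which differs from my figure, and 48.4 % after Tuesday's, holding that “each acid released ties up one nucleophile”.
- The flask gives 47.3 % now, 49.1 % after Wednesday's and 48.7 % after Tuesday's, with Friday's best at 20 points gained.

    electrophile + nucleophile → acid set free + product (k = 0.189 M⁻¹ s⁻¹)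
    nucleophile + acid set free ⇌ protonated nucleophile, settled at all times (K = 48000 M⁻¹)
    acid set free + free base ⇌ salt of the base, settled at all times (K = 2.70 M⁻¹)
    acid set free → by-product carried off (k = 0.00177 s⁻¹)
    electrophile + protic impurity → quenched substrate (k = 0.0663 M⁻¹ s⁻¹)

- In this flask, half the product step's turnover was done by 0.301 min. At 6.00 min, free nucleophile stood at 0.634 % of its charge beside 0.0563 M of protonated nucleophile. Quenching ran alongside, half done by 1.99 min, with 11 % of the impurity left at 12.0 min.
- At 12.0 min, acid set free stood at 0.00229 M against 0.0551 M protonated nucleophile, and Wednesday's brought 1.8 points. Friday's reached 67.4 %, against a raised C of 67.0 %.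
- The neighbour charged with 0.360 equiv of nucleophile has C = 18.0 %. It gives 20.1 % of product, with 50.7 % of its electrophile left.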